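Numbering: tetralin C1 (CH–aryl), C2 (C(OH)CO2H), C3 (C(OH)CH2OH), C4 (CH2). Ring A is the fused guaiacol ring, ring B the carbocycle, ring C the pendant pyrogallol ring.
Retrosynthesis: remove six O-benzyl groups, take C3(OH)–CH2OH back to a C3=CH2 alkene and then a C3 ketone, cut ring B at C1–C2, cut C2–C3 (Claisen), and cut C1–C8a (aryllithium plus aldehyde).
Enabling feature: C1 is doubly benzylic and para to both the C6 methoxy group of ring A and the 4'-oxygen of ring C, so it can give hydride to DDQ. C2 carries O and CO2R and, once C3 is a ketone, is the central carbon of a chelating 1,3-dicarbonyl.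
Forward: the ring A acid is brominated, joined to the ring C aldehyde (C8a–C1), reduced to the diarylmethane and extended by a glycolate Claisen condensation (C3–C2). Ring B is then closed by an oxidative C1–H/C2–H coupling.
Stereochemistry: C2 (absolute) comes from a chiral bis(oxazoline)–Cu(OTf)2 enolate, and C1 from the fold of the closing tether (ring C trans to the ester). C3 comes from OsO4 attack anti to the C2 benzyloxy group and ring C.
The activating ketone ends as the C3 carbinol carbon, and one hydrogenolysis removes all six benzyl groups.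

Key step: step 5

Assumption: the bis(oxazoline) enantiomer is taken to be the one that opens the enolate face that leads to (1S,2S), and both antipodes are equally available; 1, 3 and 9 are taken as purchasable.

Step 1
Reactants: 1 2-[4-(benzyloxy)-3-methoxyphenyl]acetic acid
Product: 2 2-[4-(benzyloxy)-2-bromo-5-methoxyphenyl]acetic acid
Conditions: NBS (1.05 equiv), MeCN, 0 °C to rt
Reagents that add atoms: N-bromosuccinimide, O=C1CCC(=O)N1Br
Why: Electrophilic aromatic bromination should take the free position para to the methoxy group (the future C8a), the site normally attacked in 3,4-dialkoxyphenylacetic acids, and it creates no stereocenter.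

Step 2
Reactants: 2 2-[4-(benzyloxy)-2-bromo-5-methoxyphenyl]acetic acid; 3 3,4,5-tris(benzyloxy)benzaldehyde
Product: 6 rac-7-(benzyloxy)-6-methoxy-1-[3,4,5-tris(benzyloxy)phenyl]isochroman-3-one, via dilithio carboxylate 4 (not isolated), via hydroxy acid 5 (not isolated)
Conditions: n-BuLi (2.2 equiv), THF, −78 °C; then 3, −78 to 0 °C; then 2 M HCl, rt
Reagents that add atoms: none
Why: Carboxylate formation followed by bromine–lithium exchange gives an aryllithium that undergoes 1,2-addition to the aldehyde (forming C8a–C1), and the hydroxy acid closes to the six-membered lactone on acidification; C1 is formed racemic, which is harmless because it is flattened again in steps 3 and 5.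

Step 3
Reactants: 6 rac-7-(benzyloxy)-6-methoxy-1-[3,4,5-tris(benzyloxy)phenyl]isochroman-3-one
Product: 8 2-{4-(benzyloxy)-5-methoxy-2-[3,4,5-tris(benzyloxy)benzyl]phenyl}acetic acid, via carboxy benzhydryl cation 7 (not isolated)
Conditions: Et3SiH (3 equiv), CF3CO2H (10 equiv), CH2Cl2, 0 °C
Reagents that add atoms: none
Why: Ionic hydrogenation, in which the acid ionizes the doubly benzylic C1–O bond of the lactone to a cation stabilized by the para methoxy group of ring A, Et3SiH delivers hydride, and the aryl benzyl ethers should survive the short exposure at 0 °C.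

Step 4
Reactants: 8 2-{4-(benzyloxy)-5-methoxy-2-[3,4,5-tris(benzyloxy)benzyl]phenyl}acetic acid; 9 benzyl 2-(benzyloxy)acetate
Product: 12 benzyl 2-(benzyloxy)-4-{4-(benzyloxy)-5-methoxy-2-[3,4,5-tris(benzyloxy)benzyl]phenyl}-3-oxobutanoate (racemic at C2), via lithium enolate 10 (not isolated), via acyl imidazolide 11 (not isolated)
Conditions: 8, CDI (1.1 equiv), THF, rt; separately 9 (3 equiv), LiN(SiMe3)2 (3 equiv), THF, −78 °C; combine at −78 °C; AcOH quench
Reagents that add atoms: none
Why: Crossed Claisen condensation of a preformed lithium glycolate enolate with an acyl imidazolide forms C2–C3, the excess enolate absorbs the acidic proton of the β-keto ester product, and the new C2 stereocenter is labile and racemic, which is what step 5 needs.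

Step 5
Reactants: 12 benzyl 2-(benzyloxy)-4-{4-(benzyloxy)-5-methoxy-2-[3,4,5-tris(benzyloxy)benzyl]phenyl}-3-oxobutanoate
Product: 14 benzyl (1S,2S)-2,7-bis(benzyloxy)-6-methoxy-3-oxo-1-[3,4,5-tris(benzyloxy)phenyl]-1,2,3,4-tetrahydronaphthalene-2-carboxylate, via benzhydryl cation 13 (not isolated)
Conditions: Cu(OTf)2 (10 mol %), tBu-box [2,2'-isopropylidenebis(4-tert-butyl-2-oxazoline)] (12 mol %, enantiomer chosen for the (1S,2S) configuration of 14), DDQ (1.1 equiv), 4 Å molecular sieves, CH2Cl2/MeNO2, −20 to 0 °C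
Reagents that add atoms: none
Why: DDQ abstracts hydride from C1–H to give cation 13 while Cu(OTf)2–bis(oxazoline) binds the C3 ketone and the ester carbonyl of the same molecule as a planar chelated enolate (the reduced quinone anion takes the C2 proton), and C2 then attacks C1. The closest known reaction type is the DDQ-mediated cross-dehydrogenative coupling of diarylmethanes with 1,3-dicarbonyl compounds, known in enantioselective form with chiral bis(oxazoline)–copper Lewis acids, together with the copper-catalysed SN1-type alkylation of β-keto esters by benzhydryl electrophiles. Ring B closes in a 6-(enolendo)-exo-trig mode. C2 is controlled by the ligand, whose tert-butyl groups leave one face of the chelated enolate open, so the labile C2 center of 12 is erased and rewritten under catalyst control. C1 is controlled by the fold of the tether: the cation places H toward C4 and ring C outward, and the bulky copper chelate must point away from ring A, which sets the ester anti to C8a and trans to ring C and puts the benzyloxy group cis to ring C. The step needs hydride abstraction at C1 rather than at C4 or the O-benzyl CH2 groups, secured because only C1 is doubly benzylic and para to two oxygen donors while C4 is deactivated by the C3 carbonyl, and it needs C- over O-alkylation, secured by copper holding both enolate oxygens and by the reversibility of benzhydryl enol ether formation.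

Step 6
Reactants: 14 benzyl (1S,2S)-2,7-bis(benzyloxy)-6-methoxy-3-oxo-1-[3,4,5-tris(benzyloxy)phenyl]-1,2,3,4-tetrahydronaphthalene-2-carboxylate
Product: 15 benzyl (1S,2S)-2,7-bis(benzyloxy)-6-methoxy-3-methylidene-1-[3,4,5-tris(benzyloxy)phenyl]-1,2,3,4-tetrahydronaphthalene-2-carboxylate
Conditions: Zn, CH2Br2, TiCl4, THF/CH2Cl2, 0 °C to rt
Reagents that add atoms: dibromomethane, BrCBr
Why: Takai–Lombardo methylenation, whose non-basic geminal dimetallic titanium reagent should convert the hindered and highly enolizable C3 ketone into the exocyclic alkene without touching the benzyl ester or the C1 and C2 stereocenters.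

Step 7
Reactants: 15 benzyl (1S,2S)-2,7-bis(benzyloxy)-6-methoxy-3-methylidene-1-[3,4,5-tris(benzyloxy)phenyl]-1,2,3,4-tetrahydronaphthalene-2-carboxylate
Product: 16 benzyl (1S,2S,3R)-2,7-bis(benzyloxy)-3-hydroxy-3-(hydroxymethyl)-6-methoxy-1-[3,4,5-tris(benzyloxy)phenyl]-1,2,3,4-tetrahydronaphthalene-2-carboxylate
Conditions: OsO4 (5 mol %), NMO (2 equiv), acetone/H2O, rt
Reagents that add atoms: osmium tetroxide, O=[Os](=O)(=O)=O; N-methylmorpholine N-oxide, C[N+]1([O-])CCOCC1; water, O
Why: Catalytic syn-dihydroxylation, in which OsO4 should approach the exocyclic alkene from the face anti to the allylic C2 benzyloxy group and to ring C at C1, so that the new C3–O bond is trans to the C2–O bond and cis to the ester, which is the (3R) configuration.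

Step 8
Reactants: 16 benzyl (1S,2S,3R)-2,7-bis(benzyloxy)-3-hydroxy-3-(hydroxymethyl)-6-methoxy-1-[3,4,5-tris(benzyloxy)phenyl]-1,2,3,4-tetrahydronaphthalene-2-carboxylate
Product: 17 (1S,2S,3R)-2,3,7-trihydroxy-3-(hydroxymethyl)-6-methoxy-1-(3,4,5-trihydroxyphenyl)-1,2,3,4-tetrahydronaphthalene-2-carboxylic acid
Conditions: H2 (1 atm), Pd(OH)2/C, degassed THF/MeOH, rt
Reagents that add atoms: none
Why: Catalytic hydrogenolysis should cleave the four aryl benzyl ethers, the tertiary C2 benzyl ether and the benzyl ester in one operation without touching the three stereocenters, none of which carries a benzylic C–O bond.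

Compound list
1 | 2-[4-(benzyloxy)-3-methoxyphenyl]acetic acid | COc1cc(CC(=O)O)ccc1OCc1ccccc1 | starting material
2 | 2-[4-(benzyloxy)-2-bromo-5-methoxyphenyl]acetic acid | COc1cc(CC(=O)O)c(Br)cc1OCc1ccccc1 | intermediate
3 | 3,4,5-tris(benzyloxy)benzaldehyde | O=Cc1cc(OCc2ccccc2)c(OCc2ccccc2)c(OCc2ccccc2)c1 | starting material
4 | lithium 2-[4-(benzyloxy)-2-lithio-5-methoxyphenyl]acetate (dilithio carboxylate) | COc1cc(CC(=O)O[Li])c([Li])cc1OCc1ccccc1 | intermediate
5 | rac-2-{4-(benzyloxy)-2-[hydroxy(3,4,5-tris(benzyloxy)phenyl)methyl]-5-methoxyphenyl}acetic acid (hydroxy acid) | COc1cc(CC(=O)O)c(cc1OCc1ccccc1)C(O)c1cc(OCc2ccccc2)c(OCc2ccccc2)c(OCc2ccccc2)c1 | intermediate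
6 | rac-7-(benzyloxy)-6-methoxy-1-[3,4,5-tris(benzyloxy)phenyl]isochroman-3-one | COc1cc2CC(=O)OC(c3cc(OCc4ccccc4)c(OCc4ccccc4)c(OCc4ccccc4)c3)c2cc1OCc1ccccc1 | intermediate
7 | carboxy benzhydryl cation formed by C1–O ionization of 6 | COc1cc(CC(=O)O)c(cc1OCc1ccccc1)[CH+]c1cc(OCc2ccccc2)c(OCc2ccccc2)c(OCc2ccccc2)c1 | intermediate
8 | 2-{4-(benzyloxy)-5-methoxy-2-[3,4,5-tris(benzyloxy)benzyl]phenyl}acetic acid | COc1cc(CC(=O)O)c(cc1OCc1ccccc1)Cc1cc(OCc2ccccc2)c(OCc2ccccc2)c(OCc2ccccc2)c1 | intermediate
9 | benzyl 2-(benzyloxy)acetate | O=C(COCc1ccccc1)OCc1ccccc1 | starting material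
10 | lithium enolate of 9 | [Li]OC(OCc1ccccc1)=COCc1ccccc1 | intermediate
11 | acyl imidazolide of 8 | COc1cc(CC(=O)n2ccnc2)c(cc1OCc1ccccc1)Cc1cc(OCc2ccccc2)c(OCc2ccccc2)c(OCc2ccccc2)c1 | intermediate
12 | benzyl 2-(benzyloxy)-4-{4-(benzyloxy)-5-methoxy-2-[3,4,5-tris(benzyloxy)benzyl]phenyl}-3-oxobutanoate (racemic, labile at C2) | COc1cc(CC(=O)C(OCc2ccccc2)C(=O)OCc2ccccc2)c(cc1OCc1ccccc1)Cc1cc(OCc2ccccc2)c(OCc2ccccc2)c(OCc2ccccc2)c1 | intermediate
13 | benzhydryl cation formed from 12 by loss of hydride at C1 | COc1cc(CC(=O)C(OCc2ccccc2)C(=O)OCc2ccccc2)c(cc1OCc1ccccc1)[CH+]c1cc(OCc2ccccc2)c(OCc2ccccc2)c(OCc2ccccc2)c1 | intermediate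
14 | benzyl (1S,2S)-2,7-bis(benzyloxy)-6-methoxy-3-oxo-1-[3,4,5-tris(benzyloxy)phenyl]-1,2,3,4-tetrahydronaphthalene-2-carboxylate | COc1cc2c(cc1OCc1ccccc1)[C@H](c1cc(OCc3ccccc3)c(OCc3ccccc3)c(OCc3ccccc3)c1)[C@@](OCc1ccccc1)(C(=O)OCc1ccccc1)C(=O)C2 | intermediate
15 | benzyl (1S,2S)-2,7-bis(benzyloxy)-6-methoxy-3-methylidene-1-[3,4,5-tris(benzyloxy)phenyl]-1,2,3,4-tetrahydronaphthalene-2-carboxylate | COc1cc2c(cc1OCc1ccccc1)[C@H](c1cc(OCc3ccccc3)c(OCc3ccccc3)c(OCc3ccccc3)c1)[C@@](OCc1ccccc1)(C(=O)OCc1ccccc1)C(=C)C2 | intermediate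
16 | benzyl (1S,2S,3R)-2,7-bis(benzyloxy)-3-hydroxy-3-(hydroxymethyl)-6-methoxy-1-[3,4,5-tris(benzyloxy)phenyl]-1,2,3,4-tetrahydronaphthalene-2-carboxylate | COc1cc2c(cc1OCc1ccccc1)[C@H](c1cc(OCc3ccccc3)c(OCc3ccccc3)c(OCc3ccccc3)c1)[C@@](OCc1ccccc1)(C(=O)OCc1ccccc1)[C@](O)(CO)C2 | intermediate
17 | (1S,2S,3R)-2,3,7-trihydroxy-3-(hydroxymethyl)-6-methoxy-1-(3,4,5-trihydroxyphenyl)-1,2,3,4-tetrahydronaphthalene-2-carboxylic acid | COc1cc2c(cc1O)[C@H](c1cc(O)c(O)c(O)c1)[C@@](O)(C(=O)O)[C@](O)(CO)C2 | target

Total step count: 8. Longest linear sequence: 8 steps (1 to 17).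

Steps most likely to fail

Risk 1 (step 5). DDQ may oxidize the copper-bound enolate or C4 faster than it abstracts hydride from C1. The cation may also be captured through the enol oxygen. Reversible C1–C2 ionization or weak facial discrimination may erode the stereochemical outcome. The fallback sets out from 6 and comes back at 14, and it removes the oxidant from the closure by keeping C1 at the alcohol oxidation level.
- Acid methanolysis of lactone 6 (MeOH, HC(OMe)3, TsOH) should give the methoxy ester F1.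
- LiOH in THF/H2O should give the methoxy acid F2, and CDI the methoxy acyl imidazolide F3.
- Enolate 10 under the conditions of step 4 should give the methoxy β-keto ester F4.
- Cu(OTf)2 and the same bis(oxazoline) then ionize the benzhydryl methyl ether of F4 to cation 13 without any oxidant. This is a catalytic asymmetric SN1-type alkylation of a β-keto ester by a benzhydryl electrophile, and it closes ring B to 14.

Risk 2 (step 6). Three things may block or divert the methylenation: enolization toward C4, shielding of the carbonyl by the quaternary C2, and acid-promoted migration of the new exocyclic double bond into conjugation with ring A. The fallback sets out from 14 and comes back at 17, and it makes use of that enolization.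
- KN(SiMe3)2 and PhNTf2 (THF, −78 °C) should give the enol triflate F5.
- Stille coupling with Bu3SnCH2OH (Pd(PPh3)4, LiCl, THF, reflux) should give the allylic alcohol F6.
- mCPBA/NaHCO3 should epoxidize the C3=C4 bond on the face anti to ring C and to the C2 benzyloxy group, giving the epoxy alcohol F7.
- Hydrogenolysis under the conditions of step 8 should cleave the benzylic C4–O bond of the epoxide, with the C3–O bond retained, together with the six benzyl groups to give 17.

Risk 3 (step 7). Facial selectivity on the exocyclic alkene may be poor, or attack may occur on the wrong face, which would put the C3 oxygen cis to the C2 oxygen. The fallback sets out from 14 and comes back at 16, and it inverts the sense of induction: a carbon nucleophile entering the ketone from the face that OsO4 prefers leaves the C3 oxygen on the other face.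
- Addition of (iPrO)Me2SiCH2MgCl in the presence of CeCl3 (THF, −78 °C) should give the β-hydroxysilane F8.
- Tamao–Fleming oxidation (H2O2, KF, KHCO3, THF/MeOH) should give 16.

Further compounds
F1 | step 5 | methoxy ester: methyl 2-{4-(benzyloxy)-5-methoxy-2-[methoxy(3,4,5-tris(benzyloxy)phenyl)methyl]phenyl}acetate (racemic) | COC(=O)Cc1cc(OC)c(OCc2ccccc2)cc1C(OC)c1cc(OCc2ccccc2)c(OCc2ccccc2)c(OCc2ccccc2)c1
F2 | step 5 | methoxy acid: 2-{4-(benzyloxy)-5-methoxy-2-[methoxy(3,4,5-tris(benzyloxy)phenyl)methyl]phenyl}acetic acid (racemic) | OC(=O)Cc1cc(OC)c(OCc2ccccc2)cc1C(OC)c1cc(OCc2ccccc2)c(OCc2ccccc2)c(OCc2ccccc2)c1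
F3 | step 5 | methoxy acyl imidazolide of F2 | O=C(Cc1cc(OC)c(OCc2ccccc2)cc1C(OC)c1cc(OCc2ccccc2)c(OCc2ccccc2)c(OCc2ccccc2)c1)n1ccnc1
F4 | step 5 | methoxy β-keto ester: benzyl 2-(benzyloxy)-4-{4-(benzyloxy)-5-methoxy-2-[methoxy(3,4,5-tris(benzyloxy)phenyl)methyl]phenyl}-3-oxobutanoate (stereoisomer mixture) | O=C(Cc1cc(OC)c(OCc2ccccc2)cc1C(OC)c1cc(OCc2ccccc2)c(OCc2ccccc2)c(OCc2ccccc2)c1)C(OCc1ccccc1)C(=O)OCc1ccccc1
F5 | step 6 | enol triflate: benzyl (1S,2S)-2,7-bis(benzyloxy)-6-methoxy-3-(trifluoromethylsulfonyloxy)-1-[3,4,5-tris(benzyloxy)phenyl]-1,2-dihydronaphthalene-2-carboxylate | COc1cc2c(cc1OCc1ccccc1)[C@H](c1cc(OCc3ccccc3)c(OCc3ccccc3)c(OCc3ccccc3)c1)[C@@](OCc1ccccc1)(C(=O)OCc1ccccc1)C(OS(=O)(=O)C(F)(F)F)=C2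
F6 | step 6 | allylic alcohol: benzyl (1S,2S)-2,7-bis(benzyloxy)-3-(hydroxymethyl)-6-methoxy-1-[3,4,5-tris(benzyloxy)phenyl]-1,2-dihydronaphthalene-2-carboxylate | COc1cc2c(cc1OCc1ccccc1)[C@H](c1cc(OCc3ccccc3)c(OCc3ccccc3)c(OCc3ccccc3)c1)[C@@](OCc1ccccc1)(C(=O)OCc1ccccc1)C(CO)=C2
F7 | step 6 | epoxy alcohol: benzyl (1S,2S,3S,4S)-2,7-bis(benzyloxy)-3,4-epoxy-3-(hydroxymethyl)-6-methoxy-1-[3,4,5-tris(benzyloxy)phenyl]-1,2,3,4-tetrahydronaphthalene-2-carboxylate | COc1cc2c(cc1OCc1ccccc1)[C@H](c1cc(OCc3ccccc3)c(OCc3ccccc3)c(OCc3ccccc3)c1)[C@@](OCc1ccccc1)(C(=O)OCc1ccccc1)[C@@]4(CO)O[C@H]42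
F8 | step 7 | β-hydroxysilane: benzyl (1S,2S,3S)-2,7-bis(benzyloxy)-3-hydroxy-3-{[isopropoxy(dimethyl)silyl]methyl}-6-methoxy-1-[3,4,5-tris(benzyloxy)phenyl]-1,2,3,4-tetrahydronaphthalene-2-carboxylate | COc1cc2c(cc1OCc1ccccc1)[C@H](c1cc(OCc3ccccc3)c(OCc3ccccc3)c(OCc3ccccc3)c1)[C@@](OCc1ccccc1)(C(=O)OCc1ccccc1)[C@](O)(C[Si](C)(C)OC(C)C)C2
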